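## Retrosynthetic overview

1. Rings A and B and the enone are bought intact as naringenin (1). Base opens its pyranone ring (phenolate 2) to naringenin chalcone (3), and TBSCl (4) caps the two non-chelated phenols to give 5.
2. Key disconnection: the lactone ring is cut at C4–C4a and O1–C2, into chalcone 5 and 3-phenylprop-2-ynal (6) as a cinnamoyl-thioester surrogate. A chiral carbene catalyst joins them as in the presumed biogenesis (chalcone + cinnamoyl-CoA), forming the only new ring and setting C4 (R) in lactone 7.
3. Regiocontrol: with the para-oxygen of ring A silylated, only an OH ortho to the ketone can lactonise, so only the 8-acyl lactone can form. Fluoride in the same flask frees target 8.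
4. Ring order: rings A and B preformed → flavanone ring opened (step 1) → lactone ring closed last (step 3).

Assumption: the (5aR,10bS) antipode of the aminoindanol-derived N-mesityl triazolium chloride is taken to give the 4R lactone. This has not been verified; both antipodes are sold, so the (5aS,10bR) salt is used unchanged if the first run gives 4S.

Locants: in chalcones the acyl ring A carries primed locants; in flavanones (1, F1) the primed ring is ring B.

## Route

Step 1
Reactants: 1 naringenin (racemic 5,7-dihydroxy-2-(4-hydroxyphenyl)chroman-4-one)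
Product: 3 naringenin chalcone [(E)-1-(2,4,6-trihydroxyphenyl)-3-(4-hydroxyphenyl)prop-2-en-1-one], via chalcone tripotassium phenolate 2 (not isolated)
Conditions: KOH (20% aq, excess), N2, 90 °C, 5 min; then pour into ice-cold 3 M HCl (pH 2–3), 0 °C, filter at once, dry cold
Reagents that add atoms: none
Why: E1cB retro-oxa-Michael ring opening of the flavanone (the reverse of the chalcone isomerase reaction) gives phenolate 2, which is favoured in strong base, and fast cold acidification precipitates the neutral chalcone before it re-closes; the stereocentre of 1 is destroyed, so racemic 1 suffices.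

Step 2
Reactants: 3 naringenin chalcone; 4 tert-butyldimethylsilyl chloride (TBSCl)
Product: 5 (E)-1-[4-(tert-butyldimethylsilyloxy)-2,6-dihydroxyphenyl]-3-[4-(tert-butyldimethylsilyloxy)phenyl]prop-2-en-1-one (bis-TBS chalcone)
Conditions: TBSCl (2.1 equiv), imidazole (4 equiv), DMF, −20 → 0 °C, 1 h; pH 7 buffer work-up, short silica plug
Reagents that add atoms: tert-butyldimethylsilyl chloride (4), CC(C)(C)[Si](C)(C)Cl
Why: Chemoselective phenol silylation: the 4- and 4'-OH are free and the most acidic, whereas the 2'- and 6'-OH are hydrogen-bonded to the ketone and flanked by the acyl group, so two equivalents stop at the bis-ether; no stereocentre is involved.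

Step 3
Reactants: 5 bis-TBS chalcone; 6 3-phenylprop-2-ynal
Product: 8 (4R)-5,7-dihydroxy-8-[(E)-3-(4-hydroxyphenyl)prop-2-enoyl]-4-phenylchroman-2-one (target), via bis-TBS lactone 7 (not isolated)
Conditions: 6 (1.1 equiv, slow addition), (5aR,10bS)-2-mesityl-5a,10b-dihydro-4H,6H-indeno[2,1-b][1,2,4]triazolo[4,3-d][1,4]oxazin-2-ium chloride (10 mol %), no added base, toluene, 40 °C, 24 h; then THF, Et3N·3HF (3 equiv), 0 °C → rt
Reagents that add atoms: 3-phenylprop-2-ynal (6), O=CC#Cc1ccccc1
Why: Proposed new method: the carbene converts 6 by internal redox into a catalyst-bound (E)-cinnamoyl azolium, the laboratory counterpart of cinnamoyl-CoA; a chelated ortho-OH of 5 adds to it and the hemiacetal undergoes a Coates–Claisen [3,3] shift to the adjacent ring carbon (C3' and C5' are equivalent), the indane wall of the catalyst leaving one face of the β-carbon open and so setting C4 as R; the acyl azolium then lactonises onto the same OH, the only free oxygen next to the new bond because the para-oxygen is silylated, which fixes the 8-acyl regiochemistry and releases the carbene; an O-cinnamoyl ester formed off-cycle is an activated aryl ester and can re-enter the cycle; the acidic fluoride then protonates the carbene and removes both silyl groups without opening the lactone, so the doubly benzylic C4 is not touched; the closest known reaction type is the carbene-catalysed enantioselective annulation of ynals with naphthols and kojic acids, extended here to a 2-acylphloroglucinol chalcone that carries its own enone.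

## Compound list

1 | naringenin, racemic 5,7-dihydroxy-2-(4-hydroxyphenyl)chroman-4-one | O=C1CC(c2ccc(O)cc2)Oc2cc(O)cc(O)c12 | starting material
2 | naringenin chalcone tripotassium phenolate | [K+].[K+].[K+].[O-]c1ccc(/C=C/C(=O)c2c(O)cc([O-])cc2[O-])cc1 | intermediate
3 | naringenin chalcone, (E)-1-(2,4,6-trihydroxyphenyl)-3-(4-hydroxyphenyl)prop-2-en-1-one | O=C(/C=C/c1ccc(O)cc1)c1c(O)cc(O)cc1O | intermediate
4 | tert-butyldimethylsilyl chloride | CC(C)(C)[Si](C)(C)Cl | starting material
5 | (E)-1-[4-(tert-butyldimethylsilyloxy)-2,6-dihydroxyphenyl]-3-[4-(tert-butyldimethylsilyloxy)phenyl]prop-2-en-1-one | CC(C)(C)[Si](C)(C)Oc1ccc(/C=C/C(=O)c2c(O)cc(O[Si](C)(C)C(C)(C)C)cc2O)cc1 | intermediate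
6 | 3-phenylprop-2-ynal | O=CC#Cc1ccccc1 | starting material
7 | (4R)-5-(tert-butyldimethylsilyloxy)-8-[(E)-3-[4-(tert-butyldimethylsilyloxy)phenyl]prop-2-enoyl]-7-hydroxy-4-phenylchroman-2-one | O=C1C[C@H](c2ccccc2)c2c(O[Si](C)(C)C(C)(C)C)cc(O)c(C(=O)/C=C/c3ccc(O[Si](C)(C)C(C)(C)C)cc3)c2O1 | intermediate
8 | (4R)-5,7-dihydroxy-8-[(E)-3-(4-hydroxyphenyl)prop-2-enoyl]-4-phenylchroman-2-one | O=C1C[C@H](c2ccccc2)c2c(O)cc(O)c(C(=O)/C=C/c3ccc(O)cc3)c2O1 | target

## Summary and fallbacks

Total step count: 3. Longest linear sequence: 3 (1 → 3 → 5 → 8).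

Compounds 3, 5, 7 and 8 are 2'-hydroxychalcones and are kept away from base, strong acid and methanol throughout, to avoid flavanone closure and lactone solvolysis.

Steps most likely to fail, most risky first:

Step 3. The acyl-deactivated ring A may not undergo C-alkylation, the carbene may instead catalyse oxa-Michael closure of 5 to the flavanone, a second annulation may occur at the remaining ring position, or the ee may be low. The fallback replaces covalent carbene catalysis with hydrogen-bond catalysis of an isolable acyl donor; it sets out from 5 and comes back to the route at 7. Commercial cinnamoyl chloride and 3,5-dimethylpyrazole (Et3N, CH2Cl2, 0 °C) give (E)-1-(3,5-dimethylpyrazol-1-yl)-3-phenylprop-2-en-1-one F5. Compound 5 and F5, with a quinine-derived bifunctional squaramide (10 mol %; the quinidine-derived pseudo-enantiomer if the sense is opposite) in CH2Cl2 at rt, undergo an enantioselective Friedel–Crafts conjugate addition to the open-chain (R)-acylpyrazole adduct F6. F6 lactonises in the same flask onto the only adjacent free OH with loss of 3,5-dimethylpyrazole and gives 7, which is desilylated with Et3N·3HF as in the second stage of step 3.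

Step 2. The silylation may not stop cleanly at the bis-ether, or imidazole may close 3 to naringenin. The fallback drives the protection to a self-limiting end point; it sets out from 3 and comes back at 8. TBSCl (3.3 equiv) and imidazole in DMF at rt give the tris-ether (E)-1-[2,4-bis(tert-butyldimethylsilyloxy)-6-hydroxyphenyl]-3-[4-(tert-butyldimethylsilyloxy)phenyl]prop-2-en-1-one F3; once one ortho OH is silylated the last one is fully chelated and resists. F3 and 6 under the carbene conditions of step 3 give the tris-TBS lactone F4, because the single remaining OH both directs the Claisen shift to its neighbouring carbon and closes the lactone. Et3N·3HF in the same flask then gives 8.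

Step 1. The aqueous opening may return mostly naringenin through re-closure on acidification. The fallback protects first and opens the ring under anhydrous conditions; it sets out from 1 and comes back at 5, so it also bypasses step 2. TBSCl (2.1 equiv) and imidazole in DMF silylate the 7- and 4'-OH of 1 (the 5-OH is chelated) to give racemic 7,4'-bis-O-(tert-butyldimethylsilyl)naringenin F1. LiN(SiMe3)2 (2.5 equiv) in THF, −78 → 0 °C, effects E1cB opening to the chalcone dilithium bis-phenolate F2, and a quench with AcOH at −78 °C gives 5.

## Further compounds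

F1 | step 1 | racemic 7,4'-bis-O-(tert-butyldimethylsilyl)naringenin | O=C1CC(c2ccc(O[Si](C)(C)C(C)(C)C)cc2)Oc2cc(O[Si](C)(C)C(C)(C)C)cc(O)c12
F2 | step 1 | dilithium 2',6'-bis-phenolate of chalcone 5 | [Li+].[Li+].CC(C)(C)[Si](C)(C)Oc1ccc(/C=C/C(=O)c2c([O-])cc(O[Si](C)(C)C(C)(C)C)cc2[O-])cc1
F3 | step 2 | (E)-1-[2,4-bis(tert-butyldimethylsilyloxy)-6-hydroxyphenyl]-3-[4-(tert-butyldimethylsilyloxy)phenyl]prop-2-en-1-one | CC(C)(C)[Si](C)(C)Oc1ccc(/C=C/C(=O)c2c(O)cc(O[Si](C)(C)C(C)(C)C)cc2O[Si](C)(C)C(C)(C)C)cc1
F4 | step 2 | (4R)-5,7-bis(tert-butyldimethylsilyloxy)-8-[(E)-3-[4-(tert-butyldimethylsilyloxy)phenyl]prop-2-enoyl]-4-phenylchroman-2-one | O=C1C[C@H](c2ccccc2)c2c(O[Si](C)(C)C(C)(C)C)cc(O[Si](C)(C)C(C)(C)C)c(C(=O)/C=C/c3ccc(O[Si](C)(C)C(C)(C)C)cc3)c2O1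
F5 | step 3 | (E)-1-(3,5-dimethylpyrazol-1-yl)-3-phenylprop-2-en-1-one | Cc1cc(C)n(C(=O)/C=C/c2ccccc2)n1
F6 | step 3 | (R)-open-chain acylpyrazole adduct, (3R)-3-[6-(tert-butyldimethylsilyloxy)-3-[(E)-3-[4-(tert-butyldimethylsilyloxy)phenyl]prop-2-enoyl]-2,4-dihydroxyphenyl]-1-(3,5-dimethylpyrazol-1-yl)-3-phenylpropan-1-one | Cc1cc(C)n(C(=O)C[C@H](c2ccccc2)c2c(O[Si](C)(C)C(C)(C)C)cc(O)c(C(=O)/C=C/c3ccc(O[Si](C)(C)C(C)(C)C)cc3)c2O)n1
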